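Assumptions: ring compounds are numbered as 1H‑indenes (the acid‑bearing carbon is C4), which makes the target (1R,3aR,4R,5S,7aS); ylide 4, (E)‑β‑bromostyrene 14 and both Roche ester enantiomers are taken as purchasable.

## Retrosynthetic overview

1. Target 16 ⇐ one‑pot CH2OH → CO2H oxidation of 15 ⇐ alkyne hydrozirconation/Pd coupling with (E)‑β‑bromostyrene on 13 (builds the phenyldienyl side chain).
2. 13 ⇐ electrochemical hole‑catalysed (cation‑radical) intramolecular Diels–Alder of the acyclic bis‑diene 12. This forms C3a–C7a and the C4–C5 quaternary–quaternary bond, so the cyclopentene and cyclohexene rings close in the same step.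
3. 12 ⇐ (Z)‑vinyl iodide 10 + propargyl alcohol (carboalumination/Negishi coupling); 10 ⇐ aldehyde 9 (Z‑selective iodo‑Wittig).
4. 9 ⇐ (R)‑Roche ester 1 via Wittig, dibromo‑olefination and stereoselective double Pd substitution (E,E‑dienyne arm).
5. The only purchased stereocentre is C1 (from 1); it controls C7a, C3a, C4 and C5 in the cycloaddition.

## Route

**Step 1**
Reactants: 1, methyl (R)‑3‑hydroxy‑2‑methylpropanoate ((R)‑Roche ester)
Product: 2, methyl (R)‑3‑[(tert‑butyldimethylsilyl)oxy]‑2‑methylpropanoate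
Conditions: TBSCl, imidazole, DMF, 0→23 °C
Reagents that add atoms: tert‑butyldimethylsilyl chloride, CC(C)(C)[Si](C)(C)Cl
Why: Standard silylation of a primary alcohol; the stereocentre is not touched.

**Step 2**
Reactants: 2
Product: 3, (R)‑3‑[(tert‑butyldimethylsilyl)oxy]‑2‑methylpropanal
Conditions: DIBAL‑H (1.05 equiv), CH2Cl2, −78 °C; Rochelle salt work‑up; used crude
Reagents that add atoms: none
Why: Low‑temperature partial DIBAL reduction of the ester via the stable tetrahedral aluminate gives the known Roche aldehyde without epimerisation.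

**Step 3**
Reactants: 3; 4, 2‑(triphenyl‑λ5‑phosphanylidene)propanal
Product: 5, (S,E)‑5‑[(tert‑butyldimethylsilyl)oxy]‑2,4‑dimethylpent‑2‑enal
Conditions: 4 (1.3 equiv), toluene, 90 °C
Reagents that add atoms: none beyond reactant 4
Why: Wittig olefination with a stabilised, non‑basic ylide is E‑selective (>95:5) for the trisubstituted enal and leaves the α‑stereocentre intact (the descriptor changes to S only through CIP priorities).

**Step 4**
Reactants: 5
Product: 6, (S,E)‑tert‑butyl[(6,6‑dibromo‑2,4‑dimethylhexa‑3,5‑dien‑1‑yl)oxy]dimethylsilane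
Conditions: CBr4, PPh3, 2,6‑lutidine, CH2Cl2, 0 °C
Reagents that add atoms: carbon tetrabromide, BrC(Br)(Br)Br
Why: Corey–Fuchs (Ramirez) dibromo‑olefination of the enal under buffered, non‑basic conditions; no stereocentre or alkene geometry is affected.

**Step 5**
Reactants: 6
Product: 7, tert‑butyldimethyl{[(2S,3E,5E)‑2,4,6‑trimethylnona‑3,5‑dien‑7‑yn‑1‑yl]oxy}silane
Conditions: MeC≡CZnBr (from MeC≡CMgBr + ZnBr2), Pd(DPEphos)Cl2 (5 mol%), THF, 0→23 °C; then Me2Zn, Pd(t‑Bu3P)2 (5 mol%), 23 °C, one pot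
Reagents that add atoms: 1‑propynylzinc bromide, CC#C[Zn]Br; dimethylzinc, C[Zn]C
Why: Negishi trans‑selective mono‑alkynylation of the 1,1‑dibromoalkene (the less hindered Br trans to the chain reacts first) followed by stereoretentive methylation of the remaining Br fixes the 5E geometry (alkynyl trans to chain, methyl cis) that later defines the C5 configuration.

**Step 6**
Reactants: 7
Product: 8, (2S,3E,5E)‑2,4,6‑trimethylnona‑3,5‑dien‑7‑yn‑1‑ol
Conditions: TBAF, THF, 0→23 °C
Reagents that add atoms: none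
Why: Fluoride desilylation; the dienyne and stereocentre are inert.

**Step 7**
Reactants: 8
Product: 9, (2S,3E,5E)‑2,4,6‑trimethylnona‑3,5‑dien‑7‑ynal
Conditions: Dess–Martin periodinane, NaHCO3, CH2Cl2, 0 °C; short silica plug; used immediately
Reagents that add atoms: none
Why: Buffered Dess–Martin oxidation is neutral and fast, which minimises epimerisation or conjugation of the α‑methyl‑β,γ‑unsaturated aldehyde.

**Step 8**
Reactants: 9
Product: 10, (2Z,4S,5E,7E)‑2‑iodo‑4,6,8‑trimethylundeca‑2,5,7‑trien‑9‑yne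
Conditions: EtPPh3I, n‑BuLi, THF; I2, −78 °C; NaHMDS, −20 °C; then 9, −78 °C
Reagents that add atoms: (1‑iodoethylidene)triphenylphosphorane, CC(I)=P(c1ccccc1)(c1ccccc1)c1ccccc1, made in situ from ethyltriphenylphosphonium iodide, CC[P+](c1ccccc1)(c1ccccc1)c1ccccc1.[I-], and iodine, II
Why: Stork–Zhao iodo‑Wittig olefination gives the (Z)‑2‑iodoalkene (I cis to the chain) and, as a reactive non‑stabilised ylide at −78 °C, outruns epimerisation of 9.

**Step 9**
Reactants: 10; 11, prop‑2‑yn‑1‑ol (propargyl alcohol)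
Product: 12, (2E,4Z,6S,7E,9E)‑2,4,6,8,10‑pentamethyltrideca‑2,4,7,9‑tetraen‑11‑yn‑1‑ol
Conditions: 11, Me3Al (3 equiv), Cp2ZrCl2 (0.25 equiv), (CH2Cl)2, 0→23 °C; strip volatiles; then 10, ZnCl2, Pd(PPh3)4 (5 mol%), THF, 23 °C
Reagents that add atoms: trimethylaluminium, C[Al](C)C
Why: Negishi Zr‑catalysed syn‑carboalumination of propargyl alcohol gives the (E)‑2‑methylalkenylalane, and Pd/Zn cross‑coupling with the vinyl iodide proceeds with retention on both partners to give the (2E,4Z)‑diene (THF shuts down further carboalumination of the internal alkyne).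

**Step 10**
Reactants: 12
Product: 13, [(1R,3aR,4R,5R,7aS)‑1,3,4,5,7‑pentamethyl‑5‑(prop‑1‑yn‑1‑yl)‑3a,4,5,7a‑tetrahydro‑1H‑inden‑4‑yl]methanol
Conditions: undivided cell, carbon‑felt anode / Pt cathode, (2,4‑Br2C6H3)3N (10 mol%), Bu4NPF6 (0.1 M), CH2Cl2/HFIP 9:1, 5 mM, 0 °C, constant current, 0.2–0.3 F mol⁻¹, Ar
Reagents that add atoms: none
Why: Proposed new method: the anodically generated triarylaminium (E ≈ +1.5 V vs SCE) oxidises an alkyl‑substituted diene arm of 12 to its cation radical (intramolecular hole exchange between the two arms is fast), which, as the ionised 2π partner, undergoes an intramolecular cation‑radical Diels–Alder with the neutral (7E,9E)‑diene — the 4Z geometry permits only this mode — forming C3a–C7a and the hindered C4–C5 bond suprafacially, so the E‑dienophile and E,E‑diene geometries fix C4/C5, while the trans‑fused transition state with C1–H eclipsing the C7 methyl (A1,3 strain; the cis‑fused alternative clashes C3‑Me with C7‑Me) lets the Roche‑derived C1 centre set C7a, C3a, C4 and C5; the adduct cation radical (isolated alkenes, E > +1.9 V) re‑oxidises substrate or amine, so charge is catalytic and the product is not over‑oxidised; the closest known chemistry is Bauld's aminium‑salt cation‑radical Diels–Alder between 1,3‑dienes and its electrochemical and photoredox versions, not yet shown intramolecularly for a skipped bis(diene) forming vicinal quaternary centres.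

**Step 11**
Reactants: 13; 14, (E)‑(2‑bromovinyl)benzene ((E)‑β‑bromostyrene)
Product: 15, [(1R,3aR,4R,5S,7aS)‑1,3,4,5,7‑pentamethyl‑5‑[(1E,3E)‑2‑methyl‑4‑phenylbuta‑1,3‑dien‑1‑yl]‑3a,4,5,7a‑tetrahydro‑1H‑inden‑4‑yl]methanol
Conditions: Cp2Zr(H)Cl (3 equiv), THF, 23→40 °C; then 14, ZnCl2, Pd(PPh3)4 (5 mol%), 23→40 °C
Reagents that add atoms: none beyond reactant 14 (Cp2Zr(H)Cl delivers only H)
Why: Schwartz syn‑hydrozirconation places Zr on the methyl‑bearing alkyne carbon (away from quaternary C5; the first equivalent is consumed by the OH), and Negishi Zn‑assisted Pd coupling with retention gives the (1E,3E)‑diene without touching the trisubstituted ring alkenes or any stereocentre.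

**Step 12**
Reactants: 15
Product: 16, (1R,3aR,4R,5S,7aS)‑1,3,4,5,7‑pentamethyl‑5‑[(1E,3E)‑2‑methyl‑4‑phenylbuta‑1,3‑dien‑1‑yl]‑3a,4,5,7a‑tetrahydro‑1H‑indene‑4‑carboxylic acid (27‑nor‑zyggomphic acid B)
Conditions: 1‑Me‑AZADO⁺BF4⁻ (5 mol%), NaClO2 (3 equiv), MeCN/pH 6.8 phosphate buffer, 23 °C
Reagents that add atoms: sodium chlorite, [Na+].[O-]Cl=O
Why: One‑pot oxoammonium oxidation of the hindered neopentyl alcohol to the aldehyde and in situ chlorite (Pinnick‑type) oxidation to the acid, with the HOCl by‑product consumed in catalyst turnover so the alkenes and diene survive; C4 is quaternary and cannot epimerise.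

## Compound list

1 | methyl (R)‑3‑hydroxy‑2‑methylpropanoate | C[C@H](CO)C(=O)OC | starting material
2 | methyl (R)‑3‑[(tert‑butyldimethylsilyl)oxy]‑2‑methylpropanoate | C[C@H](CO[Si](C)(C)C(C)(C)C)C(=O)OC | intermediate
3 | (R)‑3‑[(tert‑butyldimethylsilyl)oxy]‑2‑methylpropanal | C[C@H](CO[Si](C)(C)C(C)(C)C)C=O | intermediate
4 | 2‑(triphenyl‑λ5‑phosphanylidene)propanal | CC(C=O)=P(c1ccccc1)(c1ccccc1)c1ccccc1 | starting material
5 | (S,E)‑5‑[(tert‑butyldimethylsilyl)oxy]‑2,4‑dimethylpent‑2‑enal | C[C@H](CO[Si](C)(C)C(C)(C)C)/C=C(\C)C=O | intermediate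
6 | (S,E)‑tert‑butyl[(6,6‑dibromo‑2,4‑dimethylhexa‑3,5‑dien‑1‑yl)oxy]dimethylsilane | C[C@H](CO[Si](C)(C)C(C)(C)C)/C=C(\C)C=C(Br)Br | intermediate
7 | tert‑butyldimethyl{[(2S,3E,5E)‑2,4,6‑trimethylnona‑3,5‑dien‑7‑yn‑1‑yl]oxy}silane | C[C@H](CO[Si](C)(C)C(C)(C)C)/C=C(\C)/C=C(\C)C#CC | intermediate
8 | (2S,3E,5E)‑2,4,6‑trimethylnona‑3,5‑dien‑7‑yn‑1‑ol | C[C@H](CO)/C=C(\C)/C=C(\C)C#CC | intermediate
9 | (2S,3E,5E)‑2,4,6‑trimethylnona‑3,5‑dien‑7‑ynal | C[C@H](C=O)/C=C(\C)/C=C(\C)C#CC | intermediate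
10 | (2Z,4S,5E,7E)‑2‑iodo‑4,6,8‑trimethylundeca‑2,5,7‑trien‑9‑yne | I/C(C)=C\[C@@H](C)/C=C(\C)/C=C(\C)C#CC | intermediate
11 | prop‑2‑yn‑1‑ol | C#CCO | starting material
12 | (2E,4Z,6S,7E,9E)‑2,4,6,8,10‑pentamethyltrideca‑2,4,7,9‑tetraen‑11‑yn‑1‑ol | OC/C(C)=C/C(C)=C\[C@@H](C)/C=C(\C)/C=C(\C)C#CC | intermediate
13 | [(1R,3aR,4R,5R,7aS)‑1,3,4,5,7‑pentamethyl‑5‑(prop‑1‑yn‑1‑yl)‑3a,4,5,7a‑tetrahydro‑1H‑inden‑4‑yl]methanol | CC1=C[C@](C)(C#CC)[C@](C)(CO)[C@H]2C(C)=C[C@@H](C)[C@H]12 | intermediate
14 | (E)‑(2‑bromovinyl)benzene | Br/C=C/c1ccccc1 | starting material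
15 | [(1R,3aR,4R,5S,7aS)‑1,3,4,5,7‑pentamethyl‑5‑[(1E,3E)‑2‑methyl‑4‑phenylbuta‑1,3‑dien‑1‑yl]‑3a,4,5,7a‑tetrahydro‑1H‑inden‑4‑yl]methanol | CC1=C[C@](C)(/C=C(C)/C=C/c2ccccc2)[C@](C)(CO)[C@H]2C(C)=C[C@@H](C)[C@H]12 | intermediate
16 | (1R,3aR,4R,5S,7aS)‑1,3,4,5,7‑pentamethyl‑5‑[(1E,3E)‑2‑methyl‑4‑phenylbuta‑1,3‑dien‑1‑yl]‑3a,4,5,7a‑tetrahydro‑1H‑indene‑4‑carboxylic acid | CC1=C[C@](C)(/C=C(C)/C=C/c2ccccc2)[C@](C)(C(=O)O)[C@H]2C(C)=C[C@@H](C)[C@H]12 | target

## Step count and risks

Total steps: 12. Longest linear sequence: 12 (from 1; fully linear, with 4, 11 and 14 purchased).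

Steps most likely to fail:

1. **Step 10 (proposed electrochemical hole‑catalysed IMDA).** Risks are deprotonation of the doubly allylic C–H in the cation radical, stepwise closure eroding C4/C5 selectivity, and cyclobutane formation. Fallback with known chemistry: oxidise 12 with MnO2 to the (2E,4Z)‑dienal and run a thermal, Lewis‑acid‑promoted (Me2AlCl, CH2Cl2, −78→0 °C) normal‑demand IMDA through the same trans‑fused transition state, then NaBH4 to rejoin the route at 13.
2. **Step 8 (iodo‑Wittig on the epimerisable aldehyde 9).** Risks are modest yield and erosion of the C1 centre. Fallback: switch from vinyl‑iodide cross‑coupling to carbonyl olefination — Still–Gennari Z‑selective HWE on 9 with methyl 2‑[bis(2,2,2‑trifluoroethoxy)phosphoryl]propanoate at −78 °C, DIBAL, MnO2, Wittig with Ph3P=C(Me)CO2Et, then DIBAL to 12.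
3. **Step 5 (site‑ and stereoselective double Pd substitution).** Any E/Z leakage becomes the C5 epimer after step 10. Fallback: set the geometry by olefination instead — a second Wittig of 5 with ylide 4 to the (2E,4E)‑dienal, Ohira–Bestmann homologation to the terminal alkyne, then LiHMDS/MeI to give 7.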